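Winter and autumn are the two flasks I have to rank, and a colleague who trusts readings more than stories can check each step on the two earlier runs.

| flask | substrate | gas | temperature | remark | time |
|---|---|---|---|---|---|
| red | 0.14 M | 39 mM (held) | 45 °C | run made earlier |  |
| grey | 0.22 M | 39 mM (held) | 65 °C | run made earlier |  |
| winter | 0.10 M | 39 mM (held) | 80 °C |  | 20 min |
| autumn | 0.10 M | 39 mM (held) | 50 °C |  | 40 min |

| run | time / min | target / % | side product / % |
|---|---|---|---|
| red | 8.00 | 0 | 0.1 |
| red | 15.0 | 0 | 2.6 |
| red | 30.0 | 0 | 5.6 |
| red | 50.0 | 1.5 | 14.0 |
| red | 80.0 | 2.3 | 22.0 |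
| grey | 3.00 | 0 | 0.5 |
| grey | 8.00 | 1.6 | 9.4 |
| grey | 15.0 | 3.3 | 15.3 |
| grey | 25.0 | 8.0 | 20.7 |
| grey | 30.0 | 12.5 | 23.3 |

(standard deviation of a reading: 1 percentage point)

* the winner by share of target in all that became target or side product; "neither" if no more than 2 percentage points parts them (winter / autumn / neither)
* share of target in all that became target or side product, winter
* share of target in all that became target or side product, autumn

- at the start none of partner is dissolved
- candidate steps: substrate -> intermediate A; substrate <-> intermediate B; partner + intermediate B -> side product; partner + intermediate A <-> intermediate C; intermediate C -> intermediate D; partner + intermediate D -> target; intermediate B -> decomposed reagent; gas <-> partner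

In the grey run, between 15.0 min and 25.0 min, the side product gains 5.4 percentage points and the target 4.7 points. Over the next interval the target gains 4.5 points and the side product 2.6 points. So I put the change of hands near 25.0 min, and I call this the crossing time, the moment the target starts to gain on the side product. It is a reading, blurred by the scatter of 1 point. There the target's share, the selectivity, reads 27.9%, a reading I hold to the grey temperature. My rule has two parts: before its crossing a flask's side product outgains its target, and after it the reverse; and at the grey temperature a flask stopped before the crossing lies below that share.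

Now the settings. Substrate first: both flasks start at [substrate] = 0.10 M, so it parts nothing, and carrying the crossing over from 0.22 M unchanged is my assumption. Temperature moves the crossing: the side product's middle slope is 4.13 times steeper in the grey run than in the red. Scaled by that, the crossing falls at 8.63 min in winter and 72.5 min in autumn. Then time: winter's 20 min lies past its crossing, while autumn's 40 min falls short of its own. So I commit to winter ahead of autumn, and I give no share for either.

The forecast names winter, with 55% and 11%, numbers where I give an order, and uses a 3.5-fold speed-up where I read 4.13. Its ground: “Higher temperature and longer effective time both favour the target.”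

The simulation gives 84.6% for winter and 7.48% for autumn, so winter wins.

    substrate → intermediate A (k = 0.00930 s⁻¹, Ea = 103 kJ mol⁻¹)
    substrate ⇌ intermediate B (K = 0.390, k = 0.00730 s⁻¹, Ea = 110 kJ mol⁻¹, ΔH = −78.0 kJ mol⁻¹)
    partner + intermediate B → side product (k = 0.150 L mol⁻¹ s⁻¹, Ea = 53.0 kJ mol⁻¹)
    partner + intermediate A ⇌ intermediate C (K = 11.0 L mol⁻¹, k = 0.780 L mol⁻¹ s⁻¹, Ea = 42.0 kJ mol⁻¹, ΔH = −31.0 kJ mol⁻¹)
    intermediate C → intermediate D (k = 0.00270 s⁻¹, Ea = 109 kJ mol⁻¹)
    partner + intermediate D → target (k = 0.250 L mol⁻¹ s⁻¹, Ea = 64.0 kJ mol⁻¹)
    intermediate B → decomposed reagent (k = 0.00310 s⁻¹, Ea = 112 kJ mol⁻¹)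
    gas ⇌ partner, rate k8*(csat - [partner]) (kL = 0.00800 s⁻¹)
    (constants at 80 °C)

From 10.0 min to 20.0 min, winter's target gains 23 points and its side product 0.089 points. From 20.0 min to 40.0 min, autumn's side product gains 11 points and its target 1.3 points. The neighbouring flask repeats winter at 65 °C, the grey temperature, so its crossing stays at 25.0 min, later than its 20 min, and the rule puts it below 27.9%. It gives 21.4%, with 6.17% target against 22.6% side product.

(The runs come from a simulation for an exercise, noise included.)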